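**Plan**

- Retrosynthesis (atom labels follow the dihydronaphthalene core of the target: C1 carries pendant ring C, C2 the CH2OH, C3 the CO2Me, C4 is the vinylic CH, C4a/C8a join ring B to ring A): the C3–CO2Me bond is cut back to the enol triflate of a C3 ketone; C4 is then excised by cutting C3–C4 and C4–C4a; then come C2–CH2O, C1–C8a and finally the enone C=C between the two syringyl units.
- Enabling feature: ring B (C1, C2, C3, C4, C4a, C8a) is the five-membered ring of a trans-2,3-disubstituted indan-1-one plus the one carbon C4, lodged between carbonyl carbon C3 and ring A carbon C4a; C4a is para to the C7 oxygen and therefore a willing migrating group.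
- Forward order: benzylation and ring bromination, Claisen–Schmidt union of the two aryl units, closure of the five-membered ring through C1–C8a, benzyloxymethylation at C2, insertion of C4 from a diazo carbon to grow ring B to six members, then enol triflate, methoxycarbonylation and debenzylation.
- Stereochemistry: C1 is set by the chiral palladium catalyst in the ring closure to the indanone; C2 is set trans to the C1 aryl group by substrate-controlled enolate alkylation and is carried unchanged through the ring enlargement and the end game.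

Key step: step 7

Assumption: the (R)-configured bisphosphine is taken to deliver the (S)-indanone; should the sense of induction be the reverse, the (S)-ligand is used and nothing else changes.

**Route**

Step 1
Reactants: 1 acetosyringone
Product: 2 1-[4-(benzyloxy)-3,5-dimethoxyphenyl]ethan-1-one
Conditions: BnBr, K2CO3, DMF, 60 °C
Reagents that add atoms: benzyl bromide, BrCc1ccccc1
Why: Williamson ether synthesis, in which the phenoxide formed with K2CO3 displaces bromide from benzyl bromide (SN2).

Step 2
Reactants: 2 O-benzylacetosyringone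
Product: 3 1-[4-(benzyloxy)-2-bromo-3,5-dimethoxyphenyl]ethan-1-one
Conditions: NBS, MeCN, 0 °C to rt, dark
Reagents that add atoms: N-bromosuccinimide, O=C1CCC(=O)N1Br
Why: Electrophilic aromatic bromination, in which the two equivalent free ring positions are ortho and para to methoxy groups and NBS in polar, acid-free MeCN should brominate the activated ring in preference to the acetyl methyl group.

Step 3
Reactants: 4 syringaldehyde
Product: 5 4-(benzyloxy)-3,5-dimethoxybenzaldehyde
Conditions: BnBr, K2CO3, DMF, 60 °C
Reagents that add atoms: benzyl bromide, BrCc1ccccc1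
Why: Williamson ether synthesis, the phenoxide displacing bromide from benzyl bromide (SN2) while the aldehyde is left alone.

Step 4
Reactants: 3 bromo ketone; 5 O-benzylsyringaldehyde
Product: 7 (E)-1-[4-(benzyloxy)-2-bromo-3,5-dimethoxyphenyl]-3-[4-(benzyloxy)-3,5-dimethoxyphenyl]prop-2-en-1-one, via aldol adduct 6 (not isolated)
Conditions: KOH (aq), EtOH/THF, rt
Reagents that add atoms: none
Why: Claisen–Schmidt condensation (crossed aldol then E1cB dehydration), in which the aldehyde cannot enolise and the methyl ketone has a single enolisable site, so one aldol adduct forms and dehydrates to the conjugated E-enone.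

Step 5
Reactants: 7 bromochalcone
Product: 8 (3S)-5-(benzyloxy)-3-[4-(benzyloxy)-3,5-dimethoxyphenyl]-4,6-dimethoxy-2,3-dihydro-1H-inden-1-one
Conditions: Pd(OAc)2 (5 mol %), (R)-3,5-Xyl-MeO-BIPHEP (6 mol %), iPr2NEt, PhCO2H, ethylene glycol/1,4-dioxane, 100 °C
Reagents that add atoms: none
Why: Asymmetric reductive Heck cyclisation (intramolecular conjugate hydroarylation), in which zerovalent palladium inserts into the C–Br bond, the cationic arylpalladium species favoured by the hydrogen-bonding glycol medium adds to the enone β-carbon to form C1–C8a, the palladium enolate is protonated and the amine returns divalent palladium to the zerovalent state, the chiral bisphosphine choosing the enone face and so setting the benzylic stereocentre as (S).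

Step 6
Reactants: 8 (S)-3-arylindan-1-one; 9 benzyl chloromethyl ether
Product: 11 (2S,3S)-5-(benzyloxy)-3-[4-(benzyloxy)-3,5-dimethoxyphenyl]-2-[(benzyloxy)methyl]-4,6-dimethoxy-2,3-dihydro-1H-inden-1-one, via lithium enolate 10 (not isolated)
Conditions: LiN(SiMe3)2, THF, −78 °C; then BnOCH2Cl, −78 to −40 °C
Reagents that add atoms: benzyl chloromethyl ether (compound 9), ClCOCc1ccccc1
Why: Kinetic enolate alkylation (SN2 on an α-chloro ether), in which the electrophile should approach the planar enolate carbon anti to the neighbouring aryl group and so give the trans (2S,3S) product, which is also the thermodynamically preferred epimer.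

Step 7
Reactants: 11 trans-indanone; 12 trimethylsilyldiazomethane
Product: 14 (3S,4S)-6-(benzyloxy)-4-[4-(benzyloxy)-3,5-dimethoxyphenyl]-3-[(benzyloxy)methyl]-5,7-dimethoxy-3,4-dihydronaphthalen-2(1H)-one, via C-silyl ketone 13 (not isolated)
Conditions: Me3SiCHN2 (1.5 equiv), BF3·OEt2 (1.5 equiv), CH2Cl2, −78 to −20 °C; then 1 M HCl, THF, rt
Reagents that add atoms: trimethylsilyldiazomethane (compound 12), C[Si](C)(C)C=[N+]=[N-]
Why: BF3 activates the C3 carbonyl of 11, the diazo carbon adds to C3, and loss of N2 from the β-oxido diazonium species is accompanied by a 1,2-shift of ring A carbon C4a from C3 to the incoming carbon, which becomes C4, so that C3–C4 and C4–C4a form in one operation and the α-silyl ketone 13 gives up silicon on acidic work-up. The closest known reaction type is the Lewis-acid-promoted diazoalkane homologation of benzo-fused cycloalkanones (Tiffeneau–Demjanov-type ring enlargement), as in the conversion of 1-indanones into 2-tetralones. Ring B is not closed by cyclisation of a chain but arises by one-carbon enlargement of the existing five-membered ring through the 1,2-aryl shift. No lasting stereocentre is created, since the silylated C4 is transient and ends as CH2, C1 is not touched, and C2 is not the migrating carbon and keeps the trans setting that is also favoured should the α-centre equilibrate. The step needs aryl rather than C2 migration and a single insertion; the first is secured by the electron-rich migrating carbon C4a (para to the C7 benzyloxy oxygen) and by the steric bias of the silylated diazo carbon against the branched C2, the second by the bulk of silicon beside the new ketone, the low temperature and the small excess of reagent.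

Step 8
Reactants: 14 trans-2-tetralone
Product: 16 (3S,4S)-6-(benzyloxy)-4-[4-(benzyloxy)-3,5-dimethoxyphenyl]-3-[(benzyloxy)methyl]-5,7-dimethoxy-3,4-dihydronaphthalen-2-yl trifluoromethanesulfonate, via potassium enolate 15 (not isolated)
Conditions: KN(SiMe3)2, THF, −78 °C; then PhNTf2, −78 to 0 °C
Reagents that add atoms: N-phenylbis(trifluoromethanesulfonimide), O=S(=O)(N(c1ccccc1)S(=O)(=O)C(F)(F)F)C(F)(F)F
Why: Regioselective enolate O-triflation, in which the benzylic CH2 between the carbonyl and ring A is both the more acidic and the less hindered α-position, so the base should give only the arene-conjugated enolate and leave the C2 methine and its β-benzyloxy group untouched before PhNTf2 sulfonylates oxygen.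

Step 9
Reactants: 16 enol triflate
Product: 17 methyl (3R,4S)-6-(benzyloxy)-4-[4-(benzyloxy)-3,5-dimethoxyphenyl]-3-[(benzyloxy)methyl]-5,7-dimethoxy-3,4-dihydronaphthalene-2-carboxylate
Conditions: Pd(OAc)2 (5 mol %), PPh3, CO (1 atm), MeOH, Et3N, DMF, 40 °C
Reagents that add atoms: carbon monoxide, [C-]#[O+]; methanol, CO
Why: Palladium-catalysed alkoxycarbonylation of an enol triflate, in which oxidative addition of zerovalent palladium into the C–OTf bond, CO insertion and methanolysis of the acylpalladium species give the conjugated ester without moving the double bond or touching the stereocentres (the descriptor at C2 changes from S to R only through the priority rules).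

Step 10
Reactants: 17 tribenzyl ester
Product: 19 methyl (3R,4S)-6-hydroxy-4-(4-hydroxy-3,5-dimethoxyphenyl)-3-(hydroxymethyl)-5,7-dimethoxy-3,4-dihydronaphthalene-2-carboxylate, via tris(dichloroboryl) derivative 18 (not isolated)
Conditions: BCl3, C6HMe5, CH2Cl2, −78 to −40 °C; then MeOH, −78 °C, NaHCO3 work-up
Reagents that add atoms: none
Why: Lewis-acid ether cleavage with a cation scavenger, in which BCl3 ionises each benzylic C–O bond at low temperature, pentamethylbenzene captures the benzyl cations by Friedel–Crafts alkylation so that they cannot attack the electron-rich rings or the alkene, and methanolysis of the B–O bonds releases the two phenols and the primary alcohol while methyl ethers, ester and both stereocentres are left alone.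

**Compound list**

1 | acetosyringone, 1-(4-hydroxy-3,5-dimethoxyphenyl)ethan-1-one | CC(=O)c1cc(OC)c(O)c(OC)c1 | starting material
2 | 1-[4-(benzyloxy)-3,5-dimethoxyphenyl]ethan-1-one | CC(=O)c1cc(OC)c(OCc2ccccc2)c(OC)c1 | intermediate
3 | 1-[4-(benzyloxy)-2-bromo-3,5-dimethoxyphenyl]ethan-1-one | CC(=O)c1cc(OC)c(OCc2ccccc2)c(OC)c1Br | intermediate
4 | syringaldehyde, 4-hydroxy-3,5-dimethoxybenzaldehyde | COc1cc(C=O)cc(OC)c1O | starting material
5 | 4-(benzyloxy)-3,5-dimethoxybenzaldehyde | COc1cc(C=O)cc(OC)c1OCc1ccccc1 | intermediate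
6 | aldol adduct, 1-[4-(benzyloxy)-2-bromo-3,5-dimethoxyphenyl]-3-[4-(benzyloxy)-3,5-dimethoxyphenyl]-3-hydroxypropan-1-one (racemic, not isolated) | O=C(CC(O)c1cc(OC)c(OCc2ccccc2)c(OC)c1)c1cc(OC)c(OCc2ccccc2)c(OC)c1Br | intermediate
7 | (E)-1-[4-(benzyloxy)-2-bromo-3,5-dimethoxyphenyl]-3-[4-(benzyloxy)-3,5-dimethoxyphenyl]prop-2-en-1-one | O=C(/C=C/c1cc(OC)c(OCc2ccccc2)c(OC)c1)c1cc(OC)c(OCc2ccccc2)c(OC)c1Br | intermediate
8 | (3S)-5-(benzyloxy)-3-[4-(benzyloxy)-3,5-dimethoxyphenyl]-4,6-dimethoxy-2,3-dihydro-1H-inden-1-one | O=C1c2cc(OC)c(OCc3ccccc3)c(OC)c2[C@H](c2cc(OC)c(OCc3ccccc3)c(OC)c2)C1 | intermediate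
9 | benzyl chloromethyl ether | ClCOCc1ccccc1 | starting material
10 | lithium (1S)-6-(benzyloxy)-1-[4-(benzyloxy)-3,5-dimethoxyphenyl]-5,7-dimethoxy-1H-inden-3-olate (not isolated) | [Li]OC1=C[C@@H](c2cc(OC)c(OCc3ccccc3)c(OC)c2)c2c(OC)c(OCc3ccccc3)c(OC)cc12 | intermediate
11 | (2S,3S)-5-(benzyloxy)-3-[4-(benzyloxy)-3,5-dimethoxyphenyl]-2-[(benzyloxy)methyl]-4,6-dimethoxy-2,3-dihydro-1H-inden-1-one (trans) | O=C1c2cc(OC)c(OCc3ccccc3)c(OC)c2[C@H](c2cc(OC)c(OCc3ccccc3)c(OC)c2)[C@H]1COCc1ccccc1 | intermediate
12 | trimethylsilyldiazomethane | C[Si](C)(C)C=[N+]=[N-] | starting material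
13 | (3S,4S)-6-(benzyloxy)-4-[4-(benzyloxy)-3,5-dimethoxyphenyl]-3-[(benzyloxy)methyl]-5,7-dimethoxy-1-(trimethylsilyl)-3,4-dihydronaphthalen-2(1H)-one (either configuration at the silylated carbon, not isolated) | O=C1C([Si](C)(C)C)c2cc(OC)c(OCc3ccccc3)c(OC)c2[C@H](c2cc(OC)c(OCc3ccccc3)c(OC)c2)[C@H]1COCc1ccccc1 | intermediate
14 | (3S,4S)-6-(benzyloxy)-4-[4-(benzyloxy)-3,5-dimethoxyphenyl]-3-[(benzyloxy)methyl]-5,7-dimethoxy-3,4-dihydronaphthalen-2(1H)-one (trans) | O=C1Cc2cc(OC)c(OCc3ccccc3)c(OC)c2[C@H](c2cc(OC)c(OCc3ccccc3)c(OC)c2)[C@H]1COCc1ccccc1 | intermediate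
15 | potassium (3S,4S)-6-(benzyloxy)-4-[4-(benzyloxy)-3,5-dimethoxyphenyl]-3-[(benzyloxy)methyl]-5,7-dimethoxy-3,4-dihydronaphthalen-2-olate (not isolated) | [K]OC1=Cc2cc(OC)c(OCc3ccccc3)c(OC)c2[C@H](c2cc(OC)c(OCc3ccccc3)c(OC)c2)[C@H]1COCc1ccccc1 | intermediate
16 | (3S,4S)-6-(benzyloxy)-4-[4-(benzyloxy)-3,5-dimethoxyphenyl]-3-[(benzyloxy)methyl]-5,7-dimethoxy-3,4-dihydronaphthalen-2-yl trifluoromethanesulfonate | O=S(=O)(OC1=Cc2cc(OC)c(OCc3ccccc3)c(OC)c2[C@H](c2cc(OC)c(OCc3ccccc3)c(OC)c2)[C@H]1COCc1ccccc1)C(F)(F)F | intermediate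
17 | methyl (3R,4S)-6-(benzyloxy)-4-[4-(benzyloxy)-3,5-dimethoxyphenyl]-3-[(benzyloxy)methyl]-5,7-dimethoxy-3,4-dihydronaphthalene-2-carboxylate | COC(=O)C1=Cc2cc(OC)c(OCc3ccccc3)c(OC)c2[C@H](c2cc(OC)c(OCc3ccccc3)c(OC)c2)[C@H]1COCc1ccccc1 | intermediate
18 | methyl (3R,4S)-6-[(dichloroboranyl)oxy]-4-{4-[(dichloroboranyl)oxy]-3,5-dimethoxyphenyl}-3-{[(dichloroboranyl)oxy]methyl}-5,7-dimethoxy-3,4-dihydronaphthalene-2-carboxylate (not isolated) | COC(=O)C1=Cc2cc(OC)c(OB(Cl)Cl)c(OC)c2[C@H](c2cc(OC)c(OB(Cl)Cl)c(OC)c2)[C@H]1COB(Cl)Cl | intermediate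
19 | methyl (3R,4S)-6-hydroxy-4-(4-hydroxy-3,5-dimethoxyphenyl)-3-(hydroxymethyl)-5,7-dimethoxy-3,4-dihydronaphthalene-2-carboxylate, (1S,2R) in the core numbering used above | COC(=O)C1=Cc2cc(OC)c(O)c(OC)c2[C@H](c2cc(OC)c(O)c(OC)c2)[C@H]1CO | target

**Step count and risks**

Total steps: 10. Longest linear sequence: 9 steps (steps 1, 2, 4, 5, 6, 7, 8, 9, 10 from acetosyringone); step 3 is the one-step side branch.

Step 7. What may go wrong: migration of the branched C2 carbon instead of ring A carbon C4a, collapse of the adduct to an epoxide, sluggish addition to the electron-rich aryl ketone, or a second insertion into the newly formed ketone. The fallback leaves the route at 11 and returns at 14. Wittig methylenation of 11 (Ph3P=CH2 from Ph3PCH3Br and KOtBu, THF, 0 °C) would give the exocyclic alkene (2R,3S)-5-(benzyloxy)-3-[4-(benzyloxy)-3,5-dimethoxyphenyl]-2-[(benzyloxy)methyl]-4,6-dimethoxy-1-methylidene-2,3-dihydro-1H-indene F1, in which C4 is already bonded to C3. Oxidative rearrangement with PhI(OH)OTs in 95% MeOH would then attach trivalent iodine to the CH2 terminus, ring A carbon C4a would shift onto C4 with loss of iodobenzene (a phenonium-type 1,2-aryl shift, the only migration open to this cation), and hydrolysis of the resulting ketal on work-up would deliver 14. The same two bonds are made, in two operations instead of one.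

Step 5. What may go wrong: erosion of enantioselectivity through the neutral, bromide-bound arylpalladium pathway, hydrodebromination of the aryl bromide, or β-hydride elimination to the indenone instead of protonation. The fallback leaves at 7 and returns at 8. Miyaura borylation of 7 (B2pin2, PdCl2(dppf), KOAc, 1,4-dioxane, 80 °C) would give the boronate (E)-1-[4-(benzyloxy)-3,5-dimethoxy-2-(4,4,5,5-tetramethyl-1,3,2-dioxaborolan-2-yl)phenyl]-3-[4-(benzyloxy)-3,5-dimethoxyphenyl]prop-2-en-1-one F2. Rhodium-catalysed asymmetric intramolecular 1,4-addition ([RhCl(C2H4)2]2, a chiral phosphoramidite such as MonoPhos, aq K3PO4, toluene; Hayashi–Miyaura-type arylrhodium conjugate addition) would then close the five-membered ring to 8 with the stereocentre set by the ligand on monovalent rhodium.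

Step 6. What may go wrong: O-alkylation of the enolate by the hard chloromethyl ether, a second alkylation, β-elimination of benzyl alcohol from the product through proton exchange, or incomplete trans selectivity. The fallback leaves at 8 and returns at 11. The enolate of 8 would be trapped (LiN(SiMe3)2, then Me3SiCl, THF, −78 °C) as the silyl enol ether {[(1S)-6-(benzyloxy)-1-[4-(benzyloxy)-3,5-dimethoxyphenyl]-5,7-dimethoxy-1H-inden-3-yl]oxy}trimethylsilane F3. Lewis-acid-mediated alkylation of F3 with benzyl chloromethyl ether (TiCl4, CH2Cl2, −78 °C; Mukaiyama-type reaction of a silyl enol ether with an oxocarbenium ion) would then form the C2–CH2O bond anti to the aryl group under non-basic conditions, which closes off the elimination and polyalkylation paths, and give 11.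

**Further compounds**

F1 | step 7 | (2R,3S)-5-(benzyloxy)-3-[4-(benzyloxy)-3,5-dimethoxyphenyl]-2-[(benzyloxy)methyl]-4,6-dimethoxy-1-methylidene-2,3-dihydro-1H-indene | C=C1c2cc(OC)c(OCc3ccccc3)c(OC)c2[C@H](c2cc(OC)c(OCc3ccccc3)c(OC)c2)[C@H]1COCc1ccccc1
F2 | step 5 | (E)-1-[4-(benzyloxy)-3,5-dimethoxy-2-(4,4,5,5-tetramethyl-1,3,2-dioxaborolan-2-yl)phenyl]-3-[4-(benzyloxy)-3,5-dimethoxyphenyl]prop-2-en-1-one | O=C(/C=C/c1cc(OC)c(OCc2ccccc2)c(OC)c1)c1cc(OC)c(OCc2ccccc2)c(OC)c1B1OC(C)(C)C(C)(C)O1
F3 | step 6 | {[(1S)-6-(benzyloxy)-1-[4-(benzyloxy)-3,5-dimethoxyphenyl]-5,7-dimethoxy-1H-inden-3-yl]oxy}trimethylsilane | C[Si](C)(C)OC1=C[C@@H](c2cc(OC)c(OCc3ccccc3)c(OC)c2)c2c(OC)c(OCc3ccccc3)c(OC)cc12
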